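**Retrosynthetic overview**

1. Ring A (O1, carbonyl C2, C3=C4, C5, C6, C7) carries its acyl oxygen O1 on the fully substituted C7, next to a free carbinol at C1''. This is read as a cis C7–C1'' epoxide opened at its tertiary carbon by the C2 carboxyl, so the O1–C7 bond is disconnected: lactone 28 ⇐ epoxy (Z)-enoic acid 27.
2. 27 ⇐ C3=C4 by Still–Gennari union of epoxy aldehyde 14 with the α-alkylated phosphonate 24, then saponification.
3. 14 ⇐ nerol: cleavage of the terminal alkene, Still–Gennari/reduction to a (Z)-2-methyl allylic alcohol, Sharpless epoxidation (sets C7 and C1''), two-carbon extension by triflate/vinyl coupling, hydroboration, oxidation.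
4. 24 ⇐ propane-1,3-diol (Still–Gennari/reduction, PMB ether, iodide) plus alkylation of the phosphonoacetate.
5. Ring A is the only ring and is closed in step 21; the endgame is PMB removal, acetylation of the primary allylic alcohol and desilylation.

Key step: step 21

Remark on the chemistry: ring A is numbered O1, C2 (carbonyl), C3=C4, C5, C6, C7, and the carbinol carbon on C7 is C1''. A tert-butyldiphenylsilyl ether is used on the neryl oxygen so that it outlasts periodic acid, hydroxide and the acid of the key step. The stereorandom centres of 3, 4 and 24 are destroyed later and are left undefined.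

**Route**

Step 1
Reactants: 1 nerol
Product: 2 tert-butyl{[(2Z)-3,7-dimethylocta-2,6-dien-1-yl]oxy}diphenylsilane
Conditions: TBDPSCl, imidazole, DMF, 0 °C to rt
Reagents that add atoms: tert-butyl(chloro)diphenylsilane, CC(C)(C)[Si](Cl)(c1ccccc1)c1ccccc1
Why: Silylation of an unhindered primary allylic alcohol through the N-silylimidazolium species should be clean, and this silyl ether is stable to every later step before the last.

Step 2
Reactants: 2 tert-butyl{[(2Z)-3,7-dimethylocta-2,6-dien-1-yl]oxy}diphenylsilane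
Product: 3 tert-butyl{[(2Z)-5-(3,3-dimethyloxiran-2-yl)-3-methylpent-2-en-1-yl]oxy}diphenylsilane (racemic at the oxirane CH)
Conditions: mCPBA (1.0 equiv), CH2Cl2, −20 to 0 °C
Reagents that add atoms: 3-chloroperbenzoic acid, OOC(=O)c1cccc(Cl)c1
Why: Prilezhaev epoxidation should prefer the remote isopropylidene alkene, which is more electron-rich and less shielded than the alkene that is deactivated by the allylic oxygen and covered by the bulky silyl group.

Step 3
Reactants: 3 tert-butyl{[(2Z)-5-(3,3-dimethyloxiran-2-yl)-3-methylpent-2-en-1-yl]oxy}diphenylsilane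
Product: 5 (4Z)-6-[(tert-butyldiphenylsilyl)oxy]-4-methylhex-4-enal, via vicinal diol 4 (not isolated)
Conditions: H5IO6, THF/H2O, 0 °C
Reagents that add atoms: none
Why: Periodic acid hydrolyses the epoxide to the glycol and cleaves it in the same flask (Malaprade glycol cleavage), releasing acetone without touching the Z alkene or the silyl ether.

Step 4
Reactants: 5 (4Z)-6-[(tert-butyldiphenylsilyl)oxy]-4-methylhex-4-enal; 6 methyl 2-[bis(2,2,2-trifluoroethoxy)phosphoryl]propanoate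
Product: 7 methyl (2Z,6Z)-8-[(tert-butyldiphenylsilyl)oxy]-2,6-dimethylocta-2,6-dienoate
Conditions: 6, KN(SiMe3)2, 18-crown-6, THF, −78 °C; then 5
Reagents that add atoms: none
Why: In the Still–Gennari variant of the Horner–Wadsworth–Emmons olefination the electron-poor phosphonate and the crown-complexed potassium ion make elimination faster than equilibration, so the kinetic (Z)-enoate with ester and chain cis should form.

Step 5
Reactants: 7 methyl (2Z,6Z)-8-[(tert-butyldiphenylsilyl)oxy]-2,6-dimethylocta-2,6-dienoate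
Product: 8 (2Z,6Z)-8-[(tert-butyldiphenylsilyl)oxy]-2,6-dimethylocta-2,6-dien-1-ol
Conditions: i-Bu2AlH (2.2 equiv), CH2Cl2, −78 °C; aq. potassium sodium tartrate work-up
Reagents that add atoms: none
Why: Aluminium hydride 1,2-reduction of the enoate gives the allylic alcohol with the alkene geometry unchanged.

Step 6
Reactants: 8 (2Z,6Z)-8-[(tert-butyldiphenylsilyl)oxy]-2,6-dimethylocta-2,6-dien-1-ol
Product: 9 [(2S,3R)-3-{(3Z)-5-[(tert-butyldiphenylsilyl)oxy]-3-methylpent-3-en-1-yl}-2-methyloxiran-2-yl]methanol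
Conditions: Ti(Oi-Pr)4 (20 mol%), L-(+)-diethyl tartrate (24 mol%), t-BuOOH, 4 Å molecular sieves, CH2Cl2, −20 °C
Reagents that add atoms: tert-butyl hydroperoxide, CC(C)(C)OO
Why: Katsuki–Sharpless asymmetric epoxidation acts only on the allylic alcohol alkene, and the L-(+)-tartrate ligand should deliver oxygen to the face that gives the (2S,3R) cis epoxide (the same sense as nerol to (2S,3R)-epoxynerol), which sets C7 and C1''.

Step 7
Reactants: 9 [(2S,3R)-3-{(3Z)-5-[(tert-butyldiphenylsilyl)oxy]-3-methylpent-3-en-1-yl}-2-methyloxiran-2-yl]methanol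
Product: 10 [(2S,3R)-3-{(3Z)-5-[(tert-butyldiphenylsilyl)oxy]-3-methylpent-3-en-1-yl}-2-methyloxiran-2-yl]methyl trifluoromethanesulfonate (used crude)
Conditions: Tf2O, 2,6-lutidine, CH2Cl2, −78 °C
Reagents that add atoms: trifluoromethanesulfonic anhydride, O=S(=O)(OS(=O)(=O)C(F)(F)F)C(F)(F)F
Why: O-Sulfonylation of the primary alcohol at low temperature with a hindered base gives the triflate without opening the epoxide.

Step 8
Reactants: 10 [(2S,3R)-3-{(3Z)-5-[(tert-butyldiphenylsilyl)oxy]-3-methylpent-3-en-1-yl}-2-methyloxiran-2-yl]methyl trifluoromethanesulfonate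
Product: 11 (2S,3R)-3-{(3Z)-5-[(tert-butyldiphenylsilyl)oxy]-3-methylpent-3-en-1-yl}-2-methyl-2-(prop-2-en-1-yl)oxirane
Conditions: CH2=CHMgBr, CuI (10 mol%), THF/Et2O, −78 to −30 °C
Reagents that add atoms: vinylmagnesium bromide, C=C[Mg]Br
Why: Copper-catalysed SN2 coupling of a Grignard reagent with a primary triflate should be much faster at low temperature than attack on the trisubstituted epoxide, and it adds C5 and C4 without touching either stereocentre.

Step 9
Reactants: 11 (2S,3R)-3-{(3Z)-5-[(tert-butyldiphenylsilyl)oxy]-3-methylpent-3-en-1-yl}-2-methyl-2-(prop-2-en-1-yl)oxirane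
Product: 13 3-[(2S,3R)-3-{(3Z)-5-[(tert-butyldiphenylsilyl)oxy]-3-methylpent-3-en-1-yl}-2-methyloxiran-2-yl]propan-1-ol, via alkylborane 12 (not isolated)
Conditions: 9-BBN, THF, 0 °C to rt; then NaOH, H2O2, H2O, 0 °C
Reagents that add atoms: hydrogen peroxide, OO
Why: Anti-Markovnikov hydroboration–oxidation with 9-BBN should select the monosubstituted alkene over the trisubstituted one; the epoxy alcohol is kept free of acid and oxidised at once so that it does not close to a tetrahydrofuran.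

Step 10
Reactants: 13 3-[(2S,3R)-3-{(3Z)-5-[(tert-butyldiphenylsilyl)oxy]-3-methylpent-3-en-1-yl}-2-methyloxiran-2-yl]propan-1-ol
Product: 14 3-[(2S,3R)-3-{(3Z)-5-[(tert-butyldiphenylsilyl)oxy]-3-methylpent-3-en-1-yl}-2-methyloxiran-2-yl]propanal
Conditions: Dess–Martin periodinane, pyridine, CH2Cl2, 0 °C
Reagents that add atoms: none
Why: Buffered Dess–Martin oxidation converts the primary alcohol into the aldehyde under near-neutral conditions that the epoxide tolerates.

Step 11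
Reactants: 15 propane-1,3-diol
Product: 16 3-[(tert-butyldimethylsilyl)oxy]propan-1-ol
Conditions: NaH (1.0 equiv), THF, rt; then TBSCl (1.0 equiv)
Reagents that add atoms: tert-butyl(chloro)dimethylsilane, CC(C)(C)[Si](C)(C)Cl
Why: Silylation of the sparingly soluble monosodium alkoxide of a symmetrical diol should give mainly the monosilyl ether.

Step 12
Reactants: 16 3-[(tert-butyldimethylsilyl)oxy]propan-1-ol
Product: 17 3-[(tert-butyldimethylsilyl)oxy]propanal
Conditions: TEMPO (10 mol%), PhI(OAc)2, CH2Cl2, rt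
Reagents that add atoms: none
Why: Oxoammonium-mediated (TEMPO) oxidation stops at the aldehyde and is mild enough to avoid β-elimination of the silyloxy group.

Step 13
Reactants: 17 3-[(tert-butyldimethylsilyl)oxy]propanal; 6 methyl 2-[bis(2,2,2-trifluoroethoxy)phosphoryl]propanoate
Product: 18 methyl (2Z)-5-[(tert-butyldimethylsilyl)oxy]-2-methylpent-2-enoate
Conditions: 6, KN(SiMe3)2, 18-crown-6, THF, −78 °C; then 17
Reagents that add atoms: none
Why: Still–Gennari olefination under kinetic control should again give the (Z)-trisubstituted enoate, which fixes the geometry of the side-chain alkene.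

Step 14
Reactants: 18 methyl (2Z)-5-[(tert-butyldimethylsilyl)oxy]-2-methylpent-2-enoate
Product: 19 (2Z)-5-[(tert-butyldimethylsilyl)oxy]-2-methylpent-2-en-1-ol
Conditions: i-Bu2AlH (2.2 equiv), CH2Cl2, −78 °C; aq. potassium sodium tartrate work-up
Reagents that add atoms: none
Why: Aluminium hydride 1,2-reduction of the enoate gives the (Z)-allylic alcohol without isomerisation.

Step 15
Reactants: 19 (2Z)-5-[(tert-butyldimethylsilyl)oxy]-2-methylpent-2-en-1-ol
Product: 20 tert-butyl({(3Z)-5-[(4-methoxybenzyl)oxy]-4-methylpent-3-en-1-yl}oxy)dimethylsilane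
Conditions: NaH, PMBCl, Bu4NI (cat.), THF/DMF, 0 °C to rt
Reagents that add atoms: 4-methoxybenzyl chloride, COc1ccc(CCl)cc1
Why: Williamson etherification of the allylic alkoxide installs a group that is stable to base and fluoride and is later removed oxidatively.

Step 16
Reactants: 20 tert-butyl({(3Z)-5-[(4-methoxybenzyl)oxy]-4-methylpent-3-en-1-yl}oxy)dimethylsilane
Product: 21 (3Z)-5-[(4-methoxybenzyl)oxy]-4-methylpent-3-en-1-ol
Conditions: Bu4NF, THF, 0 °C to rt
Reagents that add atoms: none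
Why: Fluoride desilylation frees the homoallylic alcohol and leaves the PMB ether intact.

Step 17
Reactants: 21 (3Z)-5-[(4-methoxybenzyl)oxy]-4-methylpent-3-en-1-ol
Product: 22 1-({[(2Z)-5-iodo-2-methylpent-2-en-1-yl]oxy}methyl)-4-methoxybenzene
Conditions: I2, PPh3, imidazole, CH2Cl2, 0 °C, dark
Reagents that add atoms: iodine, II
Why: Appel-type iodination (Garegg–Samuelsson conditions) converts the primary alcohol into the iodide by SN2 displacement of the oxyphosphonium group.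

Step 18
Reactants: 22 1-({[(2Z)-5-iodo-2-methylpent-2-en-1-yl]oxy}methyl)-4-methoxybenzene; 23 methyl 2-[bis(2,2,2-trifluoroethoxy)phosphoryl]acetate
Product: 24 methyl (5Z)-2-[bis(2,2,2-trifluoroethoxy)phosphoryl]-7-[(4-methoxybenzyl)oxy]-6-methylhept-5-enoate (racemic at C2)
Conditions: 23 (2 equiv), NaH, DMF, 0 °C; then 22, rt
Reagents that add atoms: none
Why: SN2 C-alkylation of the soft, weakly basic sodium phosphonoacetate carbanion by the primary iodide should outrun elimination, and the excess of 23 suppresses dialkylation.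

Step 19
Reactants: 24 methyl (5Z)-2-[bis(2,2,2-trifluoroethoxy)phosphoryl]-7-[(4-methoxybenzyl)oxy]-6-methylhept-5-enoate; 14 3-[(2S,3R)-3-{(3Z)-5-[(tert-butyldiphenylsilyl)oxy]-3-methylpent-3-en-1-yl}-2-methyloxiran-2-yl]propanal
Product: 25 methyl (2Z,5Z)-7-[(4-methoxybenzyl)oxy]-6-methyl-2-{3-[(2S,3R)-3-{(3Z)-5-[(tert-butyldiphenylsilyl)oxy]-3-methylpent-3-en-1-yl}-2-methyloxiran-2-yl]propylidene}hept-5-enoate
Conditions: 24, KN(SiMe3)2, 18-crown-6, THF, −78 °C; then 14, −78 to −40 °C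
Reagents that add atoms: none
Why: Still–Gennari olefination with the α-alkylated phosphonate should form C3=C4 with the ester cis to the C5–C6 tether, and the preformed, weakly basic carbanion leaves the aldehyde α-position and the epoxide alone.

Step 20
Reactants: 25 methyl (2Z,5Z)-7-[(4-methoxybenzyl)oxy]-6-methyl-2-{3-[(2S,3R)-3-{(3Z)-5-[(tert-butyldiphenylsilyl)oxy]-3-methylpent-3-en-1-yl}-2-methyloxiran-2-yl]propylidene}hept-5-enoate
Product: 27 (2Z,5Z)-7-[(4-methoxybenzyl)oxy]-6-methyl-2-{3-[(2S,3R)-3-{(3Z)-5-[(tert-butyldiphenylsilyl)oxy]-3-methylpent-3-en-1-yl}-2-methyloxiran-2-yl]propylidene}hept-5-enoic acid, via lithium carboxylate 26 (not isolated)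
Conditions: LiOH·H2O, THF/MeOH/H2O, rt to 40 °C; then aq. AcOH to pH 5, 0 °C
Reagents that add atoms: lithium hydroxide monohydrate (its hydroxide oxygen ends in the carboxyl group), [Li+].[OH-].O
Why: Saponification by acyl–oxygen cleavage frees the acid while the trisubstituted epoxide, the PMB ether and the hindered silyl ether resist hydroxide; the cold, weakly acidic work-up avoids premature epoxide opening.

Step 21
Reactants: 27 (2Z,5Z)-7-[(4-methoxybenzyl)oxy]-6-methyl-2-{3-[(2S,3R)-3-{(3Z)-5-[(tert-butyldiphenylsilyl)oxy]-3-methylpent-3-en-1-yl}-2-methyloxiran-2-yl]propylidene}hept-5-enoic acid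
Product: 28 (7R)-7-{(1R,4Z)-6-[(tert-butyldiphenylsilyl)oxy]-1-hydroxy-4-methylhex-4-en-1-yl}-3-{(3Z)-5-[(4-methoxybenzyl)oxy]-4-methylpent-3-en-1-yl}-7-methyl-6,7-dihydrooxepin-2(5H)-one
Conditions: CSA (10 mol%), CH2Cl2 (0.005 M), 0 °C to rt
Reagents that add atoms: none
Why: The sulfonic acid protonates the cis C7–C1'' epoxide and weakens its C7–O bond, and the carboxyl oxygen on C2, held cis to the C5–C6 tether by the (Z)-C3=C4 alkene, attacks C7 opposite the departing oxygen, so that loss of a proton gives the O1–C7 bond and leaves the epoxide oxygen as the C1'' hydroxyl. The closest known reaction type is the acid-promoted lactonisation of trisubstituted epoxy acids to hydroxy lactones, which is routine for five- and six-membered rings and is applied here to a seven-membered one. Ring A closes in a 7-exo-tet mode, with O1, C2, C3, C4, C5, C6 and C7 in the ring and the breaking C7–O bond outside it. The new stereocentre C7 should become R by stereospecific inversion of the (7S) epoxide carbon set in step 6, while C1'' (R) is not touched. The step needs attack at C7 and not at C1'', and capture by the carboxyl before cation chemistry sets in: the tertiary carbon carries most of the positive charge and attack at C1'' would need an eight-membered endo closure, while a catalytic, non-nucleophilic Brønsted acid at high dilution and the preorganised nucleophile should keep hydride shift, elimination and oligomerisation behind.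

Step 22
Reactants: 28 (7R)-7-{(1R,4Z)-6-[(tert-butyldiphenylsilyl)oxy]-1-hydroxy-4-methylhex-4-en-1-yl}-3-{(3Z)-5-[(4-methoxybenzyl)oxy]-4-methylpent-3-en-1-yl}-7-methyl-6,7-dihydrooxepin-2(5H)-one
Product: 29 (7R)-7-{(1R,4Z)-6-[(tert-butyldiphenylsilyl)oxy]-1-hydroxy-4-methylhex-4-en-1-yl}-3-[(3Z)-5-hydroxy-4-methylpent-3-en-1-yl]-7-methyl-6,7-dihydrooxepin-2(5H)-one
Conditions: DDQ (1.3 equiv), CH2Cl2/pH 7 phosphate buffer, 0 °C
Reagents that add atoms: none
Why: Oxidative cleavage of the electron-rich PMB ether by DDQ (hydride abstraction, then hydrolysis of the oxocarbenium ion) frees the primary allylic alcohol without affecting the lactone, the silyl ether or the alkenes.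

Step 23
Reactants: 29 (7R)-7-{(1R,4Z)-6-[(tert-butyldiphenylsilyl)oxy]-1-hydroxy-4-methylhex-4-en-1-yl}-3-[(3Z)-5-hydroxy-4-methylpent-3-en-1-yl]-7-methyl-6,7-dihydrooxepin-2(5H)-one
Product: 30 (2Z)-5-[(7R)-7-{(1R,4Z)-6-[(tert-butyldiphenylsilyl)oxy]-1-hydroxy-4-methylhex-4-en-1-yl}-7-methyl-2-oxo-2,5,6,7-tetrahydrooxepin-3-yl]-2-methylpent-2-en-1-yl acetate
Conditions: AcCl (1.1 equiv), 2,4,6-collidine, CH2Cl2, −78 °C
Reagents that add atoms: acetyl chloride, CC(=O)Cl
Why: Chemoselective O-acylation with acetyl chloride and a hindered pyridine at low temperature should esterify only the primary allylic hydroxyl, because the C1'' hydroxyl is secondary and flanked by the fully substituted C7.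

Step 24
Reactants: 30 (2Z)-5-[(7R)-7-{(1R,4Z)-6-[(tert-butyldiphenylsilyl)oxy]-1-hydroxy-4-methylhex-4-en-1-yl}-7-methyl-2-oxo-2,5,6,7-tetrahydrooxepin-3-yl]-2-methylpent-2-en-1-yl acetate
Product: 31 (2Z)-5-{(7R)-7-[(1R,4Z)-1,6-dihydroxy-4-methylhex-4-en-1-yl]-7-methyl-2-oxo-2,5,6,7-tetrahydrooxepin-3-yl}-2-methylpent-2-en-1-yl acetate (CNP0286404.1)
Conditions: Bu4NF/AcOH (1:1), THF, 0 °C to rt
Reagents that add atoms: none
Why: Fluoride desilylation buffered with acetic acid removes the silyl ether without acetate cleavage or migration and without opening the lactone.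

**Compound list**

1 | nerol | CC(C)=CCC/C(C)=C\CO | starting material
2 | tert-butyl{[(2Z)-3,7-dimethylocta-2,6-dien-1-yl]oxy}diphenylsilane | CC(C)=CCC/C(C)=C\CO[Si](c1ccccc1)(c1ccccc1)C(C)(C)C | intermediate
3 | tert-butyl{[(2Z)-5-(3,3-dimethyloxiran-2-yl)-3-methylpent-2-en-1-yl]oxy}diphenylsilane (racemic) | CC1(C)OC1CC/C(C)=C\CO[Si](c1ccccc1)(c1ccccc1)C(C)(C)C | intermediate
4 | (6Z)-8-[(tert-butyldiphenylsilyl)oxy]-2,6-dimethyloct-6-ene-2,3-diol (racemic, not isolated) | CC(C)(O)C(O)CC/C(C)=C\CO[Si](c1ccccc1)(c1ccccc1)C(C)(C)C | intermediate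
5 | (4Z)-6-[(tert-butyldiphenylsilyl)oxy]-4-methylhex-4-enal | O=CCC/C(C)=C\CO[Si](c1ccccc1)(c1ccccc1)C(C)(C)C | intermediate
6 | methyl 2-[bis(2,2,2-trifluoroethoxy)phosphoryl]propanoate | COC(=O)C(C)P(=O)(OCC(F)(F)F)OCC(F)(F)F | starting material
7 | methyl (2Z,6Z)-8-[(tert-butyldiphenylsilyl)oxy]-2,6-dimethylocta-2,6-dienoate | COC(=O)/C(C)=C\CC/C(C)=C\CO[Si](c1ccccc1)(c1ccccc1)C(C)(C)C | intermediate
8 | (2Z,6Z)-8-[(tert-butyldiphenylsilyl)oxy]-2,6-dimethylocta-2,6-dien-1-ol | OC/C(C)=C\CC/C(C)=C\CO[Si](c1ccccc1)(c1ccccc1)C(C)(C)C | intermediate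
9 | [(2S,3R)-3-{(3Z)-5-[(tert-butyldiphenylsilyl)oxy]-3-methylpent-3-en-1-yl}-2-methyloxiran-2-yl]methanol | OC[C@@]1(C)[C@@H](CC/C(C)=C\CO[Si](c2ccccc2)(c2ccccc2)C(C)(C)C)O1 | intermediate
10 | [(2S,3R)-3-{(3Z)-5-[(tert-butyldiphenylsilyl)oxy]-3-methylpent-3-en-1-yl}-2-methyloxiran-2-yl]methyl trifluoromethanesulfonate | FC(F)(F)S(=O)(=O)OC[C@@]1(C)[C@@H](CC/C(C)=C\CO[Si](c2ccccc2)(c2ccccc2)C(C)(C)C)O1 | intermediate
11 | (2S,3R)-3-{(3Z)-5-[(tert-butyldiphenylsilyl)oxy]-3-methylpent-3-en-1-yl}-2-methyl-2-(prop-2-en-1-yl)oxirane | C=CC[C@@]1(C)[C@@H](CC/C(C)=C\CO[Si](c2ccccc2)(c2ccccc2)C(C)(C)C)O1 | intermediate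
12 | 9-{3-[(2S,3R)-3-{(3Z)-5-[(tert-butyldiphenylsilyl)oxy]-3-methylpent-3-en-1-yl}-2-methyloxiran-2-yl]propyl}-9-borabicyclo[3.3.1]nonane (not isolated) | B1(C2CCCC1CCC2)CCC[C@@]1(C)[C@@H](CC/C(C)=C\CO[Si](c2ccccc2)(c2ccccc2)C(C)(C)C)O1 | intermediate
13 | 3-[(2S,3R)-3-{(3Z)-5-[(tert-butyldiphenylsilyl)oxy]-3-methylpent-3-en-1-yl}-2-methyloxiran-2-yl]propan-1-ol | OCCC[C@@]1(C)[C@@H](CC/C(C)=C\CO[Si](c2ccccc2)(c2ccccc2)C(C)(C)C)O1 | intermediate
14 | 3-[(2S,3R)-3-{(3Z)-5-[(tert-butyldiphenylsilyl)oxy]-3-methylpent-3-en-1-yl}-2-methyloxiran-2-yl]propanal | O=CCC[C@@]1(C)[C@@H](CC/C(C)=C\CO[Si](c2ccccc2)(c2ccccc2)C(C)(C)C)O1 | intermediate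
15 | propane-1,3-diol | OCCCO | starting material
16 | 3-[(tert-butyldimethylsilyl)oxy]propan-1-ol | OCCCO[Si](C)(C)C(C)(C)C | intermediate
17 | 3-[(tert-butyldimethylsilyl)oxy]propanal | O=CCCO[Si](C)(C)C(C)(C)C | intermediate
18 | methyl (2Z)-5-[(tert-butyldimethylsilyl)oxy]-2-methylpent-2-enoate | COC(=O)/C(C)=C\CCO[Si](C)(C)C(C)(C)C | intermediate
19 | (2Z)-5-[(tert-butyldimethylsilyl)oxy]-2-methylpent-2-en-1-ol | OC/C(C)=C\CCO[Si](C)(C)C(C)(C)C | intermediate
20 | tert-butyl({(3Z)-5-[(4-methoxybenzyl)oxy]-4-methylpent-3-en-1-yl}oxy)dimethylsilane | COc1ccc(cc1)COC/C(C)=C\CCO[Si](C)(C)C(C)(C)C | intermediate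
21 | (3Z)-5-[(4-methoxybenzyl)oxy]-4-methylpent-3-en-1-ol | COc1ccc(cc1)COC/C(C)=C\CCO | intermediate
22 | 1-({[(2Z)-5-iodo-2-methylpent-2-en-1-yl]oxy}methyl)-4-methoxybenzene | COc1ccc(cc1)COC/C(C)=C\CCI | intermediate
23 | methyl 2-[bis(2,2,2-trifluoroethoxy)phosphoryl]acetate | COC(=O)CP(=O)(OCC(F)(F)F)OCC(F)(F)F | starting material
24 | methyl (5Z)-2-[bis(2,2,2-trifluoroethoxy)phosphoryl]-7-[(4-methoxybenzyl)oxy]-6-methylhept-5-enoate (racemic) | COc1ccc(cc1)COC/C(C)=C\CCC(C(=O)OC)P(=O)(OCC(F)(F)F)OCC(F)(F)F | intermediate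
25 | methyl (2Z,5Z)-7-[(4-methoxybenzyl)oxy]-6-methyl-2-{3-[(2S,3R)-3-{(3Z)-5-[(tert-butyldiphenylsilyl)oxy]-3-methylpent-3-en-1-yl}-2-methyloxiran-2-yl]propylidene}hept-5-enoate | COc1ccc(cc1)COC/C(C)=C\CC/C(C(=O)OC)=C/CC[C@@]1(C)[C@@H](CC/C(C)=C\CO[Si](c2ccccc2)(c2ccccc2)C(C)(C)C)O1 | intermediate
26 | lithium salt of acid 27 (not isolated) | COc1ccc(cc1)COC/C(C)=C\CC/C(C(=O)[O-])=C/CC[C@@]1(C)[C@@H](CC/C(C)=C\CO[Si](c2ccccc2)(c2ccccc2)C(C)(C)C)O1.[Li+] | intermediate
27 | (2Z,5Z)-7-[(4-methoxybenzyl)oxy]-6-methyl-2-{3-[(2S,3R)-3-{(3Z)-5-[(tert-butyldiphenylsilyl)oxy]-3-methylpent-3-en-1-yl}-2-methyloxiran-2-yl]propylidene}hept-5-enoic acid (key-step precursor) | COc1ccc(cc1)COC/C(C)=C\CC/C(C(=O)O)=C/CC[C@@]1(C)[C@@H](CC/C(C)=C\CO[Si](c2ccccc2)(c2ccccc2)C(C)(C)C)O1 | intermediate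
28 | (7R)-7-{(1R,4Z)-6-[(tert-butyldiphenylsilyl)oxy]-1-hydroxy-4-methylhex-4-en-1-yl}-3-{(3Z)-5-[(4-methoxybenzyl)oxy]-4-methylpent-3-en-1-yl}-7-methyl-6,7-dihydrooxepin-2(5H)-one (key-step product) | COc1ccc(cc1)COC/C(C)=C\CCC1=CCC[C@](C)([C@H](O)CC/C(C)=C\CO[Si](c2ccccc2)(c2ccccc2)C(C)(C)C)OC1=O | intermediate
29 | (7R)-7-{(1R,4Z)-6-[(tert-butyldiphenylsilyl)oxy]-1-hydroxy-4-methylhex-4-en-1-yl}-3-[(3Z)-5-hydroxy-4-methylpent-3-en-1-yl]-7-methyl-6,7-dihydrooxepin-2(5H)-one | OC/C(C)=C\CCC1=CCC[C@](C)([C@H](O)CC/C(C)=C\CO[Si](c2ccccc2)(c2ccccc2)C(C)(C)C)OC1=O | intermediate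
30 | (2Z)-5-[(7R)-7-{(1R,4Z)-6-[(tert-butyldiphenylsilyl)oxy]-1-hydroxy-4-methylhex-4-en-1-yl}-7-methyl-2-oxo-2,5,6,7-tetrahydrooxepin-3-yl]-2-methylpent-2-en-1-yl acetate | CC(=O)OC/C(C)=C\CCC1=CCC[C@](C)([C@H](O)CC/C(C)=C\CO[Si](c2ccccc2)(c2ccccc2)C(C)(C)C)OC1=O | intermediate
31 | (2Z)-5-{(7R)-7-[(1R,4Z)-1,6-dihydroxy-4-methylhex-4-en-1-yl]-7-methyl-2-oxo-2,5,6,7-tetrahydrooxepin-3-yl}-2-methylpent-2-en-1-yl acetate | CC(=O)OC/C(C)=C\CCC1=CCC[C@](C)([C@H](O)CC/C(C)=C\CO)OC1=O | target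

**Step count**

Total: 24 steps. Longest linear sequence: 16 steps (steps 1–10 and 19–24, from nerol); the side-chain branch (steps 11–18) joins at step 19.

**Steps most likely to fail**

1. Step 21 (key lactonisation). The seven-membered closure is slower than the five- and six-membered cases. The acid could therefore ionise C7 to a free cation, with hydride shift, elimination or loss of stereospecificity, and opening at C1'' or intermolecular esterification could compete. Fallback: the O1–C2 bond is made as an acyl–oxygen bond instead. It sets out from ester 25 and comes back at 28. HClO4 (cat.) in THF/H2O at 0 °C should open the epoxide by water at C7 with inversion to give methyl (2Z,5Z)-2-{(4R,5R,8Z)-10-[(tert-butyldiphenylsilyl)oxy]-4,5-dihydroxy-4,8-dimethyldec-8-en-1-ylidene}-7-[(4-methoxybenzyl)oxy]-6-methylhept-5-enoate F1; any opening at C1'' here would lower the enantiomeric purity. TESCl/imidazole silylates only the secondary hydroxyl to give methyl (2Z,5Z)-2-{(4R,5R,8Z)-10-[(tert-butyldiphenylsilyl)oxy]-4-hydroxy-4,8-dimethyl-5-[(triethylsilyl)oxy]dec-8-en-1-ylidene}-7-[(4-methoxybenzyl)oxy]-6-methylhept-5-enoate F2. LiOH then gives the seco acid (2Z,5Z)-2-{(4R,5R,8Z)-10-[(tert-butyldiphenylsilyl)oxy]-4-hydroxy-4,8-dimethyl-5-[(triethylsilyl)oxy]dec-8-en-1-ylidene}-7-[(4-methoxybenzyl)oxy]-6-methylhept-5-enoic acid F3, whose only free hydroxyl is the tertiary one on C7. Yamaguchi lactonisation (2,4,6-trichlorobenzoyl chloride, Et3N, then DMAP, toluene, high dilution, heating) closes ring A to (7R)-7-{(1R,4Z)-6-[(tert-butyldiphenylsilyl)oxy]-4-methyl-1-[(triethylsilyl)oxy]hex-4-en-1-yl}-3-{(3Z)-5-[(4-methoxybenzyl)oxy]-4-methylpent-3-en-1-yl}-7-methyl-6,7-dihydrooxepin-2(5H)-one F4. PPTS in MeOH removes the triethylsilyl group and returns 28.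

2. Step 19 (fragment union). The α-branched phosphonate anion may add slowly, Z-selectivity may erode if the mixture has to be warmed, and the aldehyde may enolise. Fallback: the alkene geometry is set first and the side chain is attached by cross-coupling. It sets out from aldehyde 14 (with iodide 22 and phosphonoacetate 23) and comes back at 25. α-Bromination of 23 (NaH, then Br2, THF, −78 °C) gives methyl 2-bromo-2-[bis(2,2,2-trifluoroethoxy)phosphoryl]acetate F5. Its Horner–Wadsworth–Emmons reaction with 14 (t-BuOK, 18-crown-6, THF, −78 °C) should give the (E)-α-bromo enoate with the ester cis to the tether, methyl (2E)-2-bromo-5-[(2S,3R)-3-{(3Z)-5-[(tert-butyldiphenylsilyl)oxy]-3-methylpent-3-en-1-yl}-2-methyloxiran-2-yl]pent-2-enoate F6. Zinc insertion into 22 (Zn dust, LiCl, THF) gives {(3Z)-5-[(4-methoxybenzyl)oxy]-4-methylpent-3-en-1-yl}zinc iodide F7. Negishi coupling of F6 with F7 (Pd(PPh3)4, THF/N-methylpyrrolidone, rt) proceeds with retention of alkene geometry and gives 25.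

3. Step 8 (vinyl coupling). The organocopper species may attack the epoxide, the triflate may decompose before substitution, and displacement next to the quaternary carbon may be slow. Fallback: homologation by olefination and chemoselective reduction. It sets out from epoxy alcohol 9 and comes back at aldehyde 14, bypassing steps 7–10. Parikh–Doering oxidation (SO3·pyridine, DMSO, i-Pr2NEt) gives (2R,3R)-3-{(3Z)-5-[(tert-butyldiphenylsilyl)oxy]-3-methylpent-3-en-1-yl}-2-methyloxirane-2-carbaldehyde F8, which cannot epimerise at its quaternary α-carbon. Wittig reaction with Ph3P=CHCO2Me gives methyl (2E)-3-[(2S,3R)-3-{(3Z)-5-[(tert-butyldiphenylsilyl)oxy]-3-methylpent-3-en-1-yl}-2-methyloxiran-2-yl]prop-2-enoate F9. Diimide (2-nitrobenzenesulfonylhydrazide, Et3N) should reduce only the disubstituted conjugated alkene to give methyl 3-[(2S,3R)-3-{(3Z)-5-[(tert-butyldiphenylsilyl)oxy]-3-methylpent-3-en-1-yl}-2-methyloxiran-2-yl]propanoate F10. i-Bu2AlH (1.1 equiv, CH2Cl2, −78 °C) gives 14; any over-reduced material is alcohol 13 and re-enters at step 10.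

**Further compounds**

F1 | step 21 | methyl (2Z,5Z)-2-{(4R,5R,8Z)-10-[(tert-butyldiphenylsilyl)oxy]-4,5-dihydroxy-4,8-dimethyldec-8-en-1-ylidene}-7-[(4-methoxybenzyl)oxy]-6-methylhept-5-enoate | COc1ccc(cc1)COC/C(C)=C\CC/C(C(=O)OC)=C/CC[C@](C)([C@H](O)CC/C(C)=C\CO[Si](c2ccccc2)(c2ccccc2)C(C)(C)C)O
F2 | step 21 | methyl (2Z,5Z)-2-{(4R,5R,8Z)-10-[(tert-butyldiphenylsilyl)oxy]-4-hydroxy-4,8-dimethyl-5-[(triethylsilyl)oxy]dec-8-en-1-ylidene}-7-[(4-methoxybenzyl)oxy]-6-methylhept-5-enoate | COc1ccc(cc1)COC/C(C)=C\CC/C(C(=O)OC)=C/CC[C@](C)([C@H](O[Si](CC)(CC)CC)CC/C(C)=C\CO[Si](c2ccccc2)(c2ccccc2)C(C)(C)C)O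
F3 | step 21 | (2Z,5Z)-2-{(4R,5R,8Z)-10-[(tert-butyldiphenylsilyl)oxy]-4-hydroxy-4,8-dimethyl-5-[(triethylsilyl)oxy]dec-8-en-1-ylidene}-7-[(4-methoxybenzyl)oxy]-6-methylhept-5-enoic acid | COc1ccc(cc1)COC/C(C)=C\CC/C(C(=O)O)=C/CC[C@](C)([C@H](O[Si](CC)(CC)CC)CC/C(C)=C\CO[Si](c2ccccc2)(c2ccccc2)C(C)(C)C)O
F4 | step 21 | (7R)-7-{(1R,4Z)-6-[(tert-butyldiphenylsilyl)oxy]-4-methyl-1-[(triethylsilyl)oxy]hex-4-en-1-yl}-3-{(3Z)-5-[(4-methoxybenzyl)oxy]-4-methylpent-3-en-1-yl}-7-methyl-6,7-dihydrooxepin-2(5H)-one | COc1ccc(cc1)COC/C(C)=C\CCC1=CCC[C@](C)([C@H](O[Si](CC)(CC)CC)CC/C(C)=C\CO[Si](c2ccccc2)(c2ccccc2)C(C)(C)C)OC1=O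
F5 | step 19 | methyl 2-bromo-2-[bis(2,2,2-trifluoroethoxy)phosphoryl]acetate | COC(=O)C(Br)P(=O)(OCC(F)(F)F)OCC(F)(F)F
F6 | step 19 | methyl (2E)-2-bromo-5-[(2S,3R)-3-{(3Z)-5-[(tert-butyldiphenylsilyl)oxy]-3-methylpent-3-en-1-yl}-2-methyloxiran-2-yl]pent-2-enoate | COC(=O)/C(Br)=C\CC[C@@]1(C)[C@@H](CC/C(C)=C\CO[Si](c2ccccc2)(c2ccccc2)C(C)(C)C)O1
F7 | step 19 | {(3Z)-5-[(4-methoxybenzyl)oxy]-4-methylpent-3-en-1-yl}zinc iodide | COc1ccc(cc1)COC/C(C)=C\CC[Zn]I
F8 | step 8 | (2R,3R)-3-{(3Z)-5-[(tert-butyldiphenylsilyl)oxy]-3-methylpent-3-en-1-yl}-2-methyloxirane-2-carbaldehyde | O=C[C@@]1(C)[C@@H](CC/C(C)=C\CO[Si](c2ccccc2)(c2ccccc2)C(C)(C)C)O1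
F9 | step 8 | methyl (2E)-3-[(2S,3R)-3-{(3Z)-5-[(tert-butyldiphenylsilyl)oxy]-3-methylpent-3-en-1-yl}-2-methyloxiran-2-yl]prop-2-enoate | COC(=O)/C=C/[C@@]1(C)[C@@H](CC/C(C)=C\CO[Si](c2ccccc2)(c2ccccc2)C(C)(C)C)O1
F10 | step 8 | methyl 3-[(2S,3R)-3-{(3Z)-5-[(tert-butyldiphenylsilyl)oxy]-3-methylpent-3-en-1-yl}-2-methyloxiran-2-yl]propanoate | COC(=O)CC[C@@]1(C)[C@@H](CC/C(C)=C\CO[Si](c2ccccc2)(c2ccccc2)C(C)(C)C)O1
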